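**Plan**

1. Cuts: C7–O (allylic hydroxylation of the C8=C17 methylene); C12–C13 (primary iodide plus a sulfur-stabilised butyrolactone enolate, butenolide by sulfoxide elimination); then C4–C5 and C9–C10 together, which unfolds the decalin to an acyclic epoxy diene; the chain is cut at C3=C4 (Z-olefination), C1–C2 and C6–C7 (two orthoester Claisen rearrangements) and C8–C9 (vinyl Grignard plus aldehyde).
2. Enabling feature: in ring A the equatorial C3 hydroxyl sits next to quaternary C4, the atoms C4/C5=C10/C9=C8 are in 1,5-diene spacing, and ring B carries the exocyclic C8=C17 methylene next to C9. This is the imprint of an epoxide initiator, a trisubstituted alkene relay and an allylsilane terminator.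
3. Forward order: chain built from C12 toward C19 (steps 1–8), epoxide (9–10), ring A then ring B in one operation (11), side-chain lactone (12–16), C7 hydroxyl (17).
4. Stereochemistry: C3 and C4 from Sharpless epoxidation of a (Z)-allylic alcohol (C4 is inverted on ring closure); C5, C10 and C9 from the chair–chair fold fixed by the (E)-alkene and the allylsilane geometry; C7 from axial oxygen delivery anti to the C10 methyl.

Key step: step 11

Remark: the target is read as 7-hydroxy-14-deoxyandrographolide (an ent-labdane, 7-hydroxyl axial). Positions are in labdane numbering (C19 = hydroxymethyl carbon on C4, C20 = methyl on C10). TBS = tert-butyldimethylsilyl, TMS = trimethylsilyl. Compounds 1, 2, 17, 18 and all reagents are taken as commercial.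

**Route**

Step 1
Reactants: 1 3-(TBS-oxy)propanal; 2 (2-bromoprop-2-en-1-yl)trimethylsilane
Product: 4 rac-1-(TBS-oxy)-4-[(trimethylsilyl)methyl]pent-4-en-3-ol, via Grignard reagent 3 (not isolated)
Conditions: Mg, THF, 40 °C; then 1, −78 → 0 °C; aq. NH4Cl
Reagents that add atoms: none
Why: Grignard 1,2-addition of a vinylmagnesium reagent to an unhindered aldehyde; the carbinol centre forms as a racemate and is erased in step 2.

Step 2
Reactants: 4 rac-1-(TBS-oxy)-4-[(trimethylsilyl)methyl]pent-4-en-3-ol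
Product: 5 ethyl (4Z)-7-(TBS-oxy)-4-[(trimethylsilyl)methyl]hept-4-enoate
Conditions: MeC(OEt)3 (excess), EtCO2H (cat.), 140 °C, EtOH distilled off
Reagents that add atoms: triethyl orthoacetate CC(OCC)(OCC)OCC
Why: Johnson orthoester Claisen rearrangement; the chair transition state with the CH2CH2OTBS group equatorial should put the new C6–C7 chain trans to C11 (4Z by the priority of CH2Si), and the weak acid in excess orthoester should spare the allylsilane.

Step 3
Reactants: 5 ethyl (4Z)-7-(TBS-oxy)-4-[(trimethylsilyl)methyl]hept-4-enoate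
Product: 6 (4Z)-7-(TBS-oxy)-4-[(trimethylsilyl)methyl]hept-4-enal
Conditions: i-Bu2AlH (1.1 equiv), CH2Cl2, −78 °C; MeOH, aq. KNaC4H4O6 (potassium sodium tartrate)
Reagents that add atoms: none
Why: standard low-temperature i-Bu2AlH half-reduction of an ester to the aldehyde; silyl ether and allylsilane are inert.

Step 4
Reactants: 6 (4Z)-7-(TBS-oxy)-4-[(trimethylsilyl)methyl]hept-4-enal
Product: 7 rac-(6Z)-9-(TBS-oxy)-2-methyl-6-[(trimethylsilyl)methyl]nona-1,6-dien-3-ol
Conditions: CH2=C(CH3)MgBr (1.2 equiv), THF, −78 → 0 °C; aq. NH4Cl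
Reagents that add atoms: isopropenylmagnesium bromide C=C(C)[Mg]Br
Why: Grignard 1,2-addition bringing C10, C20 and C1; the racemic carbinol is erased in step 5.

Step 5
Reactants: 7 rac-(6Z)-9-(TBS-oxy)-2-methyl-6-[(trimethylsilyl)methyl]nona-1,6-dien-3-ol
Product: 8 ethyl (4E,8Z)-11-(TBS-oxy)-4-methyl-8-[(trimethylsilyl)methyl]undeca-4,8-dienoate
Conditions: MeC(OEt)3 (excess), EtCO2H (cat.), 140 °C
Reagents that add atoms: triethyl orthoacetate CC(OCC)(OCC)OCC
Why: second Johnson–Claisen rearrangement; the chair transition state with the large chain equatorial should give the (E)-trisubstituted C5=C10 alkene that later fixes the trans ring fusion.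

Step 6
Reactants: 8 ethyl (4E,8Z)-11-(TBS-oxy)-4-methyl-8-[(trimethylsilyl)methyl]undeca-4,8-dienoate
Product: 9 (4E,8Z)-11-(TBS-oxy)-4-methyl-8-[(trimethylsilyl)methyl]undeca-4,8-dienal
Conditions: i-Bu2AlH (1.1 equiv), CH2Cl2, −78 °C; MeOH, aq. KNaC4H4O6
Reagents that add atoms: none
Why: i-Bu2AlH half-reduction of the ester to the aldehyde, as in step 3.

Step 7
Reactants: 9 (4E,8Z)-11-(TBS-oxy)-4-methyl-8-[(trimethylsilyl)methyl]undeca-4,8-dienal
Product: 10 methyl (2Z,6E,10Z)-13-(TBS-oxy)-2,6-dimethyl-10-[(trimethylsilyl)methyl]trideca-2,6,10-trienoate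
Conditions: (CF3CH2O)2P(O)CH(CH3)CO2Me, KN(SiMe3)2, 18-crown-6, THF, −78 °C
Reagents that add atoms: methyl 2-[bis(2,2,2-trifluoroethoxy)phosphoryl]propanoate COC(=O)C(C)P(=O)(OCC(F)(F)F)OCC(F)(F)F
Why: Still–Gennari olefination; the electron-poor phosphonate under dissociating conditions should give the kinetic (Z)-2-methyl enoate, which places the future C19 carbon cis to the chain.

Step 8
Reactants: 10 methyl (2Z,6E,10Z)-13-(TBS-oxy)-2,6-dimethyl-10-[(trimethylsilyl)methyl]trideca-2,6,10-trienoate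
Product: 11 (2Z,6E,10Z)-13-(TBS-oxy)-2,6-dimethyl-10-[(trimethylsilyl)methyl]trideca-2,6,10-trien-1-ol
Conditions: i-Bu2AlH (2.5 equiv), CH2Cl2, −78 → 0 °C; aq. KNaC4H4O6
Reagents that add atoms: none
Why: 1,2-reduction of the enoate by i-Bu2AlH to the allylic alcohol with retention of the (Z) geometry.

Step 9
Reactants: 11 (2Z,6E,10Z)-13-(TBS-oxy)-2,6-dimethyl-10-[(trimethylsilyl)methyl]trideca-2,6,10-trien-1-ol
Product: 12 [(2S,3R)-3-{(3E,7Z)-10-(TBS-oxy)-3-methyl-7-[(trimethylsilyl)methyl]deca-3,7-dien-1-yl}-2-methyloxiran-2-yl]methanol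
Conditions: Ti(Oi-Pr)4 (0.2 equiv), L-(+)-diethyl tartrate (0.24 equiv), t-BuOOH (2 equiv), 4 Å molecular sieves, CH2Cl2, −20 °C
Reagents that add atoms: tert-butyl hydroperoxide CC(C)(C)OO
Why: Sharpless asymmetric epoxidation, which touches only the allylic alcohol alkene; with L-(+)-tartrate a (Z)-allylic alcohol should give the (2S,3R) epoxide, the cis relationship of CH2OH and chain being retained.

Step 10
Reactants: 12 [(2S,3R)-3-{(3E,7Z)-10-(TBS-oxy)-3-methyl-7-[(trimethylsilyl)methyl]deca-3,7-dien-1-yl}-2-methyloxiran-2-yl]methanol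
Product: 13 (2S,3R)-2-[(TBS-oxy)methyl]-3-{(3E,7Z)-10-(TBS-oxy)-3-methyl-7-[(trimethylsilyl)methyl]deca-3,7-dien-1-yl}-2-methyloxirane
Conditions: t-BuMe2SiCl, imidazole, CH2Cl2, 0 °C → rt
Reagents that add atoms: tert-butyldimethylsilyl chloride CC(C)(C)[Si](C)(C)Cl
Why: silyl ether formation at the primary alcohol removes the free hydroxyl that would bind the Lewis acid and permit Payne-type isomerisation in step 11.

Step 11
Reactants: 13 (2S,3R)-2-[(TBS-oxy)methyl]-3-{(3E,7Z)-10-(TBS-oxy)-3-methyl-7-[(trimethylsilyl)methyl]deca-3,7-dien-1-yl}-2-methyloxirane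
Product: 14 (1R,2R,4aS,5R,8aS)-1-[(TBS-oxy)methyl]-5-[2-(TBS-oxy)ethyl]-1,4a-dimethyl-6-methylidenedecahydronaphthalen-2-ol
Conditions: MeAlCl2 (2 equiv), CH2Cl2 (0.005 M), −78 → −40 °C; Et3N, MeOH; aq. NaHCO3
Reagents that add atoms: none
Why: MeAlCl2 binds the epoxide oxygen and the C4–O bond ionises with backside participation of the C5=C10 alkene (ring A, 6-endo-trig on the alkene with endo opening of the epoxide at its tertiary carbon); the developing tertiary C10 cation is captured by C9 of the allylsilane (ring B, 6-endo-trig, forming the C9–C10 bond and the C10 quaternary centre), and the β-silyl cation at C8 loses Me3Si to chloride, leaving the C8=C17 methylene. The closest known reaction type is the Lewis acid promoted, epoxide-initiated and allylsilane-terminated cation–olefin polycyclization of epoxy polyenes, which is known for epoxides carrying an etherified hydroxymethyl group. C3 keeps its (R) configuration and its oxygen becomes the equatorial hydroxyl, while C4 is inverted by anti attack, so the CH2OTBS group that was cis to the chain on the epoxide becomes the axial C19 group and the methyl becomes equatorial. C5 and C10 arise by anti addition across the (E)-C5=C10 alkene in a chair–chair fold (trans ring fusion, C20 axial and cis to the C3 oxygen), and C9 is set by the allylsilane geometry (C7 trans to C11), which places the CH2CH2OTBS chain equatorial. The step needs ionisation at C4 and not at C3, and loss of silicon and not of a proton or capture by the C12 ether oxygen at C8; the tertiary epoxide carbon, the preorganised 1,5-diene and the aligned C–Si bond should secure this at low temperature and high dilution. The absolute configuration of all five ring stereocentres then follows from the (2S,3R) epoxide.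

Step 12
Reactants: 14 (1R,2R,4aS,5R,8aS)-1-[(TBS-oxy)methyl]-5-[2-(TBS-oxy)ethyl]-1,4a-dimethyl-6-methylidenedecahydronaphthalen-2-ol
Product: 15 (1R,2R,4aS,5R,8aS)-5-(2-hydroxyethyl)-1-(hydroxymethyl)-1,4a-dimethyl-6-methylidenedecahydronaphthalen-2-ol
Conditions: n-Bu4NF (3 equiv), THF, rt → 45 °C
Reagents that add atoms: none
Why: fluoride-induced cleavage of both silyl ethers (desilylation), the neopentyl C19 ether needing gentle warming; no stereocentre is touched.

Step 13
Reactants: 15 (1R,2R,4aS,5R,8aS)-5-(2-hydroxyethyl)-1-(hydroxymethyl)-1,4a-dimethyl-6-methylidenedecahydronaphthalen-2-ol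
Product: 16 (1R,2R,4aS,5R,8aS)-1-(hydroxymethyl)-5-(2-iodoethyl)-1,4a-dimethyl-6-methylidenedecahydronaphthalen-2-ol
Conditions: PPh3 (1.15 equiv), I2 (1.1 equiv), imidazole (2.5 equiv), THF, 0 °C
Reagents that add atoms: iodine II
Why: Appel-type iodination, which should be sterically selective for the unhindered primary C12 hydroxyl over the neopentyl C19 and the hindered secondary C3 hydroxyls.

Step 14
Reactants: 17 3-bromooxolan-2-one (racemate); 18 benzenethiol
Product: 19 rac-3-(phenylsulfanyl)oxolan-2-one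
Conditions: Et3N, CH2Cl2, 0 °C → rt
Reagents that add atoms: none
Why: SN2 displacement of the activated α-bromide by thiolate (thioether formation).

Step 15
Reactants: 16 (1R,2R,4aS,5R,8aS)-1-(hydroxymethyl)-5-(2-iodoethyl)-1,4a-dimethyl-6-methylidenedecahydronaphthalen-2-ol; 19 rac-3-(phenylsulfanyl)oxolan-2-one
Product: 21 3-{2-[(1R,4aS,5R,6R,8aS)-6-hydroxy-5-(hydroxymethyl)-5,8a-dimethyl-2-methylidenedecahydronaphthalen-1-yl]ethyl}-3-(phenylsulfanyl)oxolan-2-one (both epimers at the lactone carbon), via lithium enolate 20 (not isolated)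
Conditions: 19 (3 equiv), LiN(i-Pr)2 (3 equiv), THF, −78 °C; then 16, DMPU, −78 °C → rt
Reagents that add atoms: none
Why: SN2 alkylation of the sulfur-stabilised lactone enolate by the primary iodide forms the C12–C13 bond; the enolate is too weakly basic to deprotonate the free hydroxyls, and the new sulfide-bearing centre is destroyed in step 16.

Step 16
Reactants: 21 3-{2-[(1R,4aS,5R,6R,8aS)-6-hydroxy-5-(hydroxymethyl)-5,8a-dimethyl-2-methylidenedecahydronaphthalen-1-yl]ethyl}-3-(phenylsulfanyl)oxolan-2-one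
Product: 23 3-{2-[(1R,4aS,5R,6R,8aS)-6-hydroxy-5-(hydroxymethyl)-5,8a-dimethyl-2-methylidenedecahydronaphthalen-1-yl]ethyl}furan-2(5H)-one (14-deoxyandrographolide), via sulfoxide 22 (not isolated)
Conditions: mCPBA (1.0 equiv), CH2Cl2, −78 °C; aq. NaHCO3; then toluene, CaCO3, 110 °C
Reagents that add atoms: none
Why: sulfide oxidation followed by thermal syn-elimination of the sulfoxide, which in 3-alkyl-3-sulfinyl butyrolactones goes toward the ring CH2 to give the endocyclic butenolide; at −78 °C the peracid should oxidise sulfur far faster than the 1,1-disubstituted alkene.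

Step 17
Reactants: 23 14-deoxyandrographolide
Product: 24 3-{2-[(1S,3S,4aS,5R,6R,8aS)-3,6-dihydroxy-5-(hydroxymethyl)-5,8a-dimethyl-2-methylidenedecahydronaphthalen-1-yl]ethyl}furan-2(5H)-one (target)
Conditions: SeO2 (0.3 equiv), t-BuOOH (3 equiv), CH2Cl2, rt
Reagents that add atoms: selenium dioxide O=[Se]=O (oxygen carrier); tert-butyl hydroperoxide CC(C)(C)OO (terminal oxidant)
Why: SeO2 ene reaction at C17 followed by [2,3]-sigmatropic shift (Sharpless–Umbreit allylic hydroxylation) should deliver oxygen to the ring methylene C7 on the face anti to the axial C10 methyl, giving the axial 7-hydroxyl with the exocyclic alkene restored; the electron-poor butenolide alkene should not react.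

**Compound list**

1 | 3-[(tert-butyldimethylsilyl)oxy]propanal | CC(C)(C)[Si](C)(C)OCCC=O | starting material
2 | (2-bromoprop-2-en-1-yl)trimethylsilane | C=C(Br)C[Si](C)(C)C | starting material
3 | [3-(trimethylsilyl)prop-1-en-2-yl]magnesium bromide | C=C([Mg]Br)C[Si](C)(C)C | intermediate
4 | rac-1-[(tert-butyldimethylsilyl)oxy]-4-[(trimethylsilyl)methyl]pent-4-en-3-ol | CC(C)(C)[Si](C)(C)OCCC(O)C(=C)C[Si](C)(C)C | intermediate
5 | ethyl (4Z)-7-[(tert-butyldimethylsilyl)oxy]-4-[(trimethylsilyl)methyl]hept-4-enoate | CCOC(=O)CC/C(C[Si](C)(C)C)=C/CCO[Si](C)(C)C(C)(C)C | intermediate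
6 | (4Z)-7-[(tert-butyldimethylsilyl)oxy]-4-[(trimethylsilyl)methyl]hept-4-enal | O=CCC/C(C[Si](C)(C)C)=C/CCO[Si](C)(C)C(C)(C)C | intermediate
7 | rac-(6Z)-9-[(tert-butyldimethylsilyl)oxy]-2-methyl-6-[(trimethylsilyl)methyl]nona-1,6-dien-3-ol | C=C(C)C(O)CC/C(C[Si](C)(C)C)=C/CCO[Si](C)(C)C(C)(C)C | intermediate
8 | ethyl (4E,8Z)-11-[(tert-butyldimethylsilyl)oxy]-4-methyl-8-[(trimethylsilyl)methyl]undeca-4,8-dienoate | CCOC(=O)CC/C(C)=C/CC/C(C[Si](C)(C)C)=C/CCO[Si](C)(C)C(C)(C)C | intermediate
9 | (4E,8Z)-11-[(tert-butyldimethylsilyl)oxy]-4-methyl-8-[(trimethylsilyl)methyl]undeca-4,8-dienal | O=CCC/C(C)=C/CC/C(C[Si](C)(C)C)=C/CCO[Si](C)(C)C(C)(C)C | intermediate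
10 | methyl (2Z,6E,10Z)-13-[(tert-butyldimethylsilyl)oxy]-2,6-dimethyl-10-[(trimethylsilyl)methyl]trideca-2,6,10-trienoate | COC(=O)/C(C)=C\CC/C(C)=C/CC/C(C[Si](C)(C)C)=C/CCO[Si](C)(C)C(C)(C)C | intermediate
11 | (2Z,6E,10Z)-13-[(tert-butyldimethylsilyl)oxy]-2,6-dimethyl-10-[(trimethylsilyl)methyl]trideca-2,6,10-trien-1-ol | OC/C(C)=C\CC/C(C)=C/CC/C(C[Si](C)(C)C)=C/CCO[Si](C)(C)C(C)(C)C | intermediate
12 | [(2S,3R)-3-{(3E,7Z)-10-[(tert-butyldimethylsilyl)oxy]-3-methyl-7-[(trimethylsilyl)methyl]deca-3,7-dien-1-yl}-2-methyloxiran-2-yl]methanol | OC[C@]1(C)O[C@@H]1CC/C(C)=C/CC/C(C[Si](C)(C)C)=C/CCO[Si](C)(C)C(C)(C)C | intermediate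
13 | (2S,3R)-2-{[(tert-butyldimethylsilyl)oxy]methyl}-3-{(3E,7Z)-10-[(tert-butyldimethylsilyl)oxy]-3-methyl-7-[(trimethylsilyl)methyl]deca-3,7-dien-1-yl}-2-methyloxirane | CC(C)(C)[Si](C)(C)OC[C@]1(C)O[C@@H]1CC/C(C)=C/CC/C(C[Si](C)(C)C)=C/CCO[Si](C)(C)C(C)(C)C | intermediate
14 | (1R,2R,4aS,5R,8aS)-1-{[(tert-butyldimethylsilyl)oxy]methyl}-5-{2-[(tert-butyldimethylsilyl)oxy]ethyl}-1,4a-dimethyl-6-methylidenedecahydronaphthalen-2-ol | C=C1[C@@H](CCO[Si](C)(C)C(C)(C)C)[C@]2(C)CC[C@@H](O)[C@@](C)(CO[Si](C)(C)C(C)(C)C)[C@H]2CC1 | intermediate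
15 | (1R,2R,4aS,5R,8aS)-5-(2-hydroxyethyl)-1-(hydroxymethyl)-1,4a-dimethyl-6-methylidenedecahydronaphthalen-2-ol | C=C1[C@@H](CCO)[C@]2(C)CC[C@@H](O)[C@@](C)(CO)[C@H]2CC1 | intermediate
16 | (1R,2R,4aS,5R,8aS)-1-(hydroxymethyl)-5-(2-iodoethyl)-1,4a-dimethyl-6-methylidenedecahydronaphthalen-2-ol | C=C1[C@@H](CCI)[C@]2(C)CC[C@@H](O)[C@@](C)(CO)[C@H]2CC1 | intermediate
17 | 3-bromooxolan-2-one (racemate) | O=C1OCCC1Br | starting material
18 | benzenethiol | Sc1ccccc1 | starting material
19 | rac-3-(phenylsulfanyl)oxolan-2-one | O=C1OCCC1Sc1ccccc1 | intermediate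
20 | lithium 3-(phenylsulfanyl)-4,5-dihydrofuran-2-olate | [Li+].[O-]C1=C(Sc2ccccc2)CCO1 | intermediate
21 | 3-{2-[(1R,4aS,5R,6R,8aS)-6-hydroxy-5-(hydroxymethyl)-5,8a-dimethyl-2-methylidenedecahydronaphthalen-1-yl]ethyl}-3-(phenylsulfanyl)oxolan-2-one (both epimers at the lactone carbon) | C=C1[C@@H](CCC2(Sc3ccccc3)CCOC2=O)[C@]2(C)CC[C@@H](O)[C@@](C)(CO)[C@H]2CC1 | intermediate
22 | 3-{2-[(1R,4aS,5R,6R,8aS)-6-hydroxy-5-(hydroxymethyl)-5,8a-dimethyl-2-methylidenedecahydronaphthalen-1-yl]ethyl}-3-(phenylsulfinyl)oxolan-2-one (mixture of isomers) | C=C1[C@@H](CCC2(S(=O)c3ccccc3)CCOC2=O)[C@]2(C)CC[C@@H](O)[C@@](C)(CO)[C@H]2CC1 | intermediate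
23 | 3-{2-[(1R,4aS,5R,6R,8aS)-6-hydroxy-5-(hydroxymethyl)-5,8a-dimethyl-2-methylidenedecahydronaphthalen-1-yl]ethyl}furan-2(5H)-one (14-deoxyandrographolide) | C=C1[C@@H](CCC2=CCOC2=O)[C@]2(C)CC[C@@H](O)[C@@](C)(CO)[C@H]2CC1 | intermediate
24 | 3-{2-[(1S,3S,4aS,5R,6R,8aS)-3,6-dihydroxy-5-(hydroxymethyl)-5,8a-dimethyl-2-methylidenedecahydronaphthalen-1-yl]ethyl}furan-2(5H)-one | C=C1[C@@H](CCC2=CCOC2=O)[C@]2(C)CC[C@@H](O)[C@@](C)(CO)[C@H]2C[C@@H]1O | target

**Step count and risks**

Total steps: 17. Longest linear sequence: 16 (steps 1–13 and 15–17); step 14 is a one-step side branch.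

Most likely to fail:

Step 11. Ionisation next to the silyloxymethyl group may be slow, so hydride shift to a C3 ketone, arrest after ring A, or capture of the C8 cation by the C12 ether oxygen could compete with the full cascade. The fallback closes both rings by an oxidative radical cyclization in which C4 is an electrophilic keto-ester radical and not a cation. It sets out from aldehyde 9. 8-Phenylmenthyl propanoate F1, its enantiomer chosen to give the drawn decalin configuration of F4, is made from the commercial alcohol with propanoyl chloride and pyridine. Its lithium enolate (LiN(i-Pr)2, THF, −78 °C) adds to 9 to give the hydroxy ester F2, and Dess–Martin periodinane gives the 2-methyl-3-oxo ester F3. Mn(OAc)3·2H2O with Yb(OTf)3 in CF3CH2OH at −5 °C should then form ring A and ring B, with the allylsilane again giving the C8=C17 methylene after oxidation of the β-silyl radical and loss of silicon. The product is the bicyclic keto ester F4, with the ester axial as is usual for trivalent-manganese cyclizations of such keto esters and the absolute sense assumed to come from face shielding by the auxiliary. LiAlH4 reduces the C3 ketone to the equatorial alcohol, converts the ester into the C19 alcohol and releases the auxiliary, giving the diol F5. n-Bu4NF then gives triol 15, where the route is rejoined.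

Step 17. The allylic hydroxylation may run on to the enone, or the [2,3]-shift may show incomplete facial selectivity on the unprotected triol. The fallback sets out from 23 and uses an oxidation–reduction sequence in place of the direct hydroxylation. The oxidation with SeO2 and t-BuOOH is run to full consumption of 23, and the crude allylic alcohols (24 together with its C7 epimer, 3-{2-[(1S,3R,4aS,5R,6R,8aS)-3,6-dihydroxy-5-(hydroxymethyl)-5,8a-dimethyl-2-methylidenedecahydronaphthalen-1-yl]ethyl}furan-2(5H)-one F6) are oxidised with MnO2 in CH2Cl2. MnO2 attacks only the allylic hydroxyl and gives the 7-oxo compound F7. Catalyst-controlled 1,2-reduction with BH3·SMe2 and (R)-2-methyl-CBS-oxazaborolidine in THF at −20 °C is then expected to deliver hydride to the face that gives the (7S) axial alcohol, which is 24.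

Step 13. The phosphonium iodide reagent may also engage the free 1,3-diol (cyclic phosphorane formation, substitution at C19 or dehydration at C3), which would erode site selectivity. The fallback sets out from 14 and keeps C19 silylated during the iodination. Pyridinium p-toluenesulfonate in MeOH at rt should cleave only the unhindered primary silyl ether and give (1R,2R,4aS,5R,8aS)-1-{[(tert-butyldimethylsilyl)oxy]methyl}-5-(2-hydroxyethyl)-1,4a-dimethyl-6-methylidenedecahydronaphthalen-2-ol F8. PPh3, I2 and imidazole then give the iodide F9, whose only free hydroxyl is the hindered one at C3. HF·pyridine in THF removes the remaining silyl group and gives 16, where the route is rejoined.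

Further compounds
F1 | step 11 | 8-phenylmenthyl propanoate (one enantiomer; auxiliary stereochemistry not shown in F1–F4) | CC(C)(c1ccccc1)C1CCC(CC1OC(=O)CC)C
F2 | step 11 | 8-phenylmenthyl (6E,10Z)-13-[(tert-butyldimethylsilyl)oxy]-3-hydroxy-2,6-dimethyl-10-[(trimethylsilyl)methyl]trideca-6,10-dienoate (diastereomer mixture at C2 and C3) | CC(C)(c1ccccc1)C1CCC(CC1OC(=O)C(C)C(O)CC/C(C)=C/CC/C(C[Si](C)(C)C)=C/CCO[Si](C)(C)C(C)(C)C)C
F3 | step 11 | 8-phenylmenthyl (6E,10Z)-13-[(tert-butyldimethylsilyl)oxy]-2,6-dimethyl-3-oxo-10-[(trimethylsilyl)methyl]trideca-6,10-dienoate (both C2 epimers) | CC(C)(c1ccccc1)C1CCC(CC1OC(=O)C(C)C(=O)CC/C(C)=C/CC/C(C[Si](C)(C)C)=C/CCO[Si](C)(C)C(C)(C)C)C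
F4 | step 11 | 8-phenylmenthyl (1S,4aS,5R,8aS)-5-{2-[(tert-butyldimethylsilyl)oxy]ethyl}-1,4a-dimethyl-6-methylidene-2-oxodecahydronaphthalene-1-carboxylate | C=C1[C@@H](CCO[Si](C)(C)C(C)(C)C)[C@]2(C)CCC(=O)[C@@](C)(C(=O)OC3CC(C)CCC3C(C)(C)c3ccccc3)[C@H]2CC1
F5 | step 11 | (1R,2R,4aS,5R,8aS)-5-{2-[(tert-butyldimethylsilyl)oxy]ethyl}-1-(hydroxymethyl)-1,4a-dimethyl-6-methylidenedecahydronaphthalen-2-ol | C=C1[C@@H](CCO[Si](C)(C)C(C)(C)C)[C@]2(C)CC[C@@H](O)[C@@](C)(CO)[C@H]2CC1
F6 | step 17 | 3-{2-[(1S,3R,4aS,5R,6R,8aS)-3,6-dihydroxy-5-(hydroxymethyl)-5,8a-dimethyl-2-methylidenedecahydronaphthalen-1-yl]ethyl}furan-2(5H)-one | C=C1[C@@H](CCC2=CCOC2=O)[C@]2(C)CC[C@@H](O)[C@@](C)(CO)[C@H]2C[C@H]1O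
F7 | step 17 | 3-{2-[(1S,4aS,5R,6R,8aR)-6-hydroxy-5-(hydroxymethyl)-5,8a-dimethyl-2-methylidene-3-oxodecahydronaphthalen-1-yl]ethyl}furan-2(5H)-one | C=C1[C@@H](CCC2=CCOC2=O)[C@]2(C)CC[C@@H](O)[C@@](C)(CO)[C@H]2CC1=O
F8 | step 13 | (1R,2R,4aS,5R,8aS)-1-{[(tert-butyldimethylsilyl)oxy]methyl}-5-(2-hydroxyethyl)-1,4a-dimethyl-6-methylidenedecahydronaphthalen-2-ol | C=C1[C@@H](CCO)[C@]2(C)CC[C@@H](O)[C@@](C)(CO[Si](C)(C)C(C)(C)C)[C@H]2CC1
F9 | step 13 | (1R,2R,4aS,5R,8aS)-1-{[(tert-butyldimethylsilyl)oxy]methyl}-5-(2-iodoethyl)-1,4a-dimethyl-6-methylidenedecahydronaphthalen-2-ol | C=C1[C@@H](CCI)[C@]2(C)CC[C@@H](O)[C@@](C)(CO[Si](C)(C)C(C)(C)C)[C@H]2CC1
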